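**Remark:** The target has no stereocentre and is achiral, so the requirement of a single enantiomer is met trivially and no step needs stereocontrol.

## Structural features

Gentiside E is a benzene ring (C1–C6) with three contiguous substituents: an ester carbonyl carbon (C7) on C1 and free hydroxyl groups on C2 and C3. The ester oxygen carries an unbranched, saturated C18 chain (C1′–C18′); there is no second ring and no stereocentre. The C2 hydroxyl is hydrogen-bonded to the C7 carbonyl (salicylate motif). The C2/C3 pair is a catechol, which is easily oxidised to an ortho-quinone under basic aerobic conditions and binds metals strongly. The ester is the only other sensitive group (hydrolysis, transesterification). The difficulty is therefore connectivity and chemoselectivity, not stereochemistry. C7 must sit ortho to the catechol (the 1,2,3-pattern, which ordinary electrophilic substitution of a catechol does not favour), and it must be joined to a waxy, non-volatile alcohol used in near-stoichiometric amount while two phenolic nucleophiles compete. C7 is the single atom linking the arene and the chain; the key step exploits this by delivering C7 as carbon monoxide and forming both of its skeletal bonds, C1–C7 and C7–O, in one catalytic operation at the brominated carbon that becomes C1.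

## Logic of the disconnections

**7 ⇒ 6.** The two phenolic O–H bonds of 7 are traced back to two O–CH2Ph bonds. The cut is made because a free catechol would bind and reduce palladium(II) and would offer two further O–H nucleophiles in the key step. No skeletal simplification is gained, but the key step becomes a clean three-partner reaction. The forward step must remove both benzyl groups without touching the alkyl ester or oxidising the liberated catechol, which points to neutral hydrogenolysis.

**6 ⇒ 2 + 3 + 4 (key disconnection).** Both skeletal bonds of the carbonyl carbon are cut at once: the ring-carbon–carbonyl C–C bond and the carbonyl–oxygen C–O bond. Because the carbonyl carbon is the only atom linking arene and chain, cutting on both sides of it dissolves 6 into three simple partners: the aryl bromide 2, the one-carbon unit 3 and the unmodified alcohol 4. The 1,2,3-substitution pattern is reduced to the position of a halogen. The forward step must form the acyl–metal species 5 by oxidative addition and insertion of 3 faster than any direct aryl–oxygen coupling, and 5 must be intercepted by 4 present only in near-stoichiometric amount.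

**2 ⇒ 1.** The two benzylic C–O bonds are cut to return to 1, which is commercial and already carries bromine on the carbon next to the diol. The gain is a starting material in which the regiochemical problem is solved by purchase. The forward step must alkylate both oxygens completely, including the one flanked by bromine, with exclusion of air.

## Other disconnections considered

**Alternative 1:** (the first that comes to mind) Cut the acyl C7–O bond, or the O–C1′ bond. Forward: 2,3-dihydroxybenzoic acid A1 and 4 under acid-catalysed esterification with azeotropic removal of water, or the carboxylate of A1 and 1-bromooctadecane A2 by O-alkylation, each giving 7 in one step. It is shorter on paper. The chosen plan is preferred on mechanistic grounds: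
- The carboxyl group of A1 is hydrogen-bonded to and flanked by the C2 hydroxyl, which deactivates it.
- Fischer esterification is an equilibrium normally driven by excess alcohol as solvent, which a solid C18 alcohol cannot provide and which cannot be distilled off afterwards.
- Any activation of A1 as an acyl electrophile exposes two free phenols to self-acylation.
- Alkylation with A2 pits carboxylate against phenoxide oxygen.

**Alternative 2:** Cut only the C1–C7 bond, with polarity reversal at the ring. Forward: directed ortho-lithiation of 1,2-bis(methoxymethoxy)benzene A3 to 2,3-bis(methoxymethoxy)phenyllithium A4, C-acylation with octadecyl chloroformate A5 to octadecyl 2,3-bis(methoxymethoxy)benzoate A6, and acid removal of the acetals to 7. The chosen plan is preferred because: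
- A4 can add a second time to the ester A6 once it forms, so inverse addition to excess A5 would be needed.
- A5 is a waxy, phosgene-derived reagent, poorly soluble at the low temperature the organolithium demands, and is itself made from 4.
- The union joins two components stoichiometrically under cryogenic conditions, whereas the chosen step joins three under catalysis and uses 4 as it is.

**Alternative 3:** Cut the C3–O bond. Forward: ortho-formylation of octadecyl 2-hydroxybenzoate A7 to octadecyl 3-formyl-2-hydroxybenzoate A8, then Dakin oxidation of the aldehyde to the C3 hydroxyl, giving 7. The chosen plan is preferred because: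
- A7 still has to be made by the conventional esterification, so the first disconnection is not avoided.
- The phenol of A7 is deactivated by the ortho ester, so formylation should be sluggish and divided between C3 and C5.
- The Dakin step exposes both the ester and the new catechol to basic peroxide.
- The sequence is linear and adjusts one substituent per step.

Key step: step 2

## Route

**Step 1**
Reactants: 1 3-bromobenzene-1,2-diol (3-bromocatechol)
Product: 2 1,2-bis(benzyloxy)-3-bromobenzene
Conditions: BnBr (2.3 equiv), K2CO3 (3 equiv), DMF, N2, rt → 50 °C
Reagents that add atoms: benzyl bromide, BrCc1ccccc1
Why: Double Williamson ether synthesis: carbonate deprotonates both phenols and each phenoxide displaces bromide from the benzylic halide by SN2. The aryl C–Br bond is inert here, and exclusion of air protects the catecholate from oxidation.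

**Step 2**
Reactants: 2 1,2-bis(benzyloxy)-3-bromobenzene; 3 carbon monoxide; 4 octadecan-1-ol (1.2 equiv)
Product: 6 octadecyl 2,3-bis(benzyloxy)benzoate, via bromo[2,3-bis(benzyloxy)benzoyl](Xantphos)palladium(II) 5 (not isolated)
Conditions: Pd(OAc)2 (3 mol%), Xantphos (3.5 mol%), Et3N (3 equiv), CO (1 atm, balloon), toluene, 100 °C
Reagents that add atoms: none
Why: This is a palladium-catalysed three-component alkoxycarbonylation of an aryl bromide (Heck-type carbonylation) at atmospheric pressure with the wide-bite-angle ligand Xantphos, a known reaction type for alkyl benzoates. Pd(0)–Xantphos should add oxidatively to the only C–Br bond of 2, and coordination and migratory insertion of 3 should give the aroyl complex 5. Attack of 4 on the acyl group of 5, assisted by Et3N, should release 6 and triethylammonium bromide and return Pd(0), so both bonds of the carbonyl carbon (aryl C–C and acyl C–O) are made in one catalytic turnover. No ring is closed and no stereocentre is created. The step needs regioselectivity, which is fixed by the position of bromine in 2 (the carbon flanking the dioxygenated carbons), and chemoselectivity in the capture of 5, which is secured because 4 is the only O–H nucleophile once both phenols are benzyl ethers. CO insertion should outrun direct C–O coupling because aryl-to-acyl migration is fast under 1 atm CO and is helped by relief of strain next to the ortho benzyloxy group, while the chelating diphosphine keeps palladium in solution at low CO pressure and disfavours β-hydride loss from a palladium alkoxide of 4. Benzyl ethers, the arene and the saturated chain are inert to Pd(0), CO and amine base at 100 °C.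

**Step 3**
Reactants: 6 octadecyl 2,3-bis(benzyloxy)benzoate
Product: 7 octadecyl 2,3-dihydroxybenzoate (Gentiside E)
Conditions: H2 (1 atm), 10% Pd/C, EtOAc–THF (1:1), rt; filtration under N2
Reagents that add atoms: none
Why: Heterogeneous hydrogenolysis of benzyl aryl ethers: both benzylic C–O bonds should be cleaved to toluene under neutral conditions, while the octadecyl ester (no benzylic or allylic C–O bond), the arene and the chain are untouched. The catechol is released without base under a reducing atmosphere, so it should not oxidise.

## Compound list

1 | 3-bromobenzene-1,2-diol (3-bromocatechol) | Oc1cccc(Br)c1O | starting material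
2 | 1,2-bis(benzyloxy)-3-bromobenzene | Brc1cccc(OCc2ccccc2)c1OCc1ccccc1 | intermediate
3 | carbon monoxide | [C-]#[O+] | starting material
4 | octadecan-1-ol | CCCCCCCCCCCCCCCCCCO | starting material
5 | bromo[2,3-bis(benzyloxy)benzoyl](Xantphos)palladium(II), Xantphos = 4,5-bis(diphenylphosphino)-9,9-dimethylxanthene bound through both phosphorus atoms | O=C(c1cccc(OCc2ccccc2)c1OCc1ccccc1)[Pd-2]1(Br)[P+](c2ccccc2)(c2ccccc2)c2cccc3c2Oc2c(cccc2[P+]1(c1ccccc1)c1ccccc1)C3(C)C | intermediate (not isolated)
6 | octadecyl 2,3-bis(benzyloxy)benzoate | CCCCCCCCCCCCCCCCCCOC(=O)c1cccc(OCc2ccccc2)c1OCc1ccccc1 | intermediate
7 | octadecyl 2,3-dihydroxybenzoate (Gentiside E) | CCCCCCCCCCCCCCCCCCOC(=O)c1cccc(O)c1O | target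

## Step count and risk assessment

Total step count: 3. Longest linear sequence: 3 steps (1 → 2 → 6 → 7); 3 and 4 enter at step 2.

**Step 2 (key step).** The most likely failure is slow alcoholysis of 5, because 4 is present only in near-stoichiometric amount and not as solvent. The catalyst would then rest as 5, lose CO and aggregate to palladium black, or a palladium alkoxide of 4 would undergo β-hydride elimination and cause reductive loss of bromine from 2. Oxidative addition into the electron-rich, ortho-substituted C–Br bond under CO may also be sluggish. Fallback, setting out from 2: bromine–lithium exchange (n-BuLi, THF, −78 °C) should give 2,3-bis(benzyloxy)phenyllithium F1, which is carboxylated with dry CO2 and acidified (aq. HCl) to 2,3-bis(benzyloxy)benzoic acid F2. Carbodiimide coupling of F2 with 4 (DCC, cat. DMAP, CH2Cl2, rt) then returns to the route at 6. With both phenols masked there is no competing phenol acylation and no hydrogen-bond deactivation, so this two-component esterification should be clean.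

**Step 1.** The likely problems are incomplete second O-alkylation at the oxygen flanked by bromine and the first benzyloxy group, and air oxidation of the catecholate before alkylation is complete. Fallback, setting out from 1: both oxygens are tied up in one operation as a cyclic ketal (2,2-dimethoxypropane, cat. TsOH, benzene, reflux with removal of methanol) to give 4-bromo-2,2-dimethyl-1,3-benzodioxole F3. F3 is carbonylated with 3 and 4 under the conditions of step 2, through the corresponding aroyl complex bromo(2,2-dimethyl-1,3-benzodioxole-4-carbonyl)(Xantphos)palladium(II) F4, to octadecyl 2,2-dimethyl-1,3-benzodioxole-4-carboxylate F5. Acid hydrolysis of the ketal (TFA–H2O, CH2Cl2, rt) then comes back to the route at 7, bypassing 2 and 6.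

**Step 3.** Hydrogenolysis may stall after loss of the first benzyl group, through poor solubility of the waxy substrate or poisoning of the catalyst by traces of phosphine or bromide carried over from step 2. Oxidation of the liberated catechol on the catalyst during filtration in air is a second risk. Fallback, setting out from 6: Lewis-acid debenzylation with BCl3 and pentamethylbenzene as a non-Lewis-basic benzyl-cation scavenger (CH2Cl2, −78 °C) should cleave both aryl benzyl ethers without touching the ester and arrive directly at 7, so this fallback makes no new compound (F0).

## Further compounds

F1 | step 2 | 2,3-bis(benzyloxy)phenyllithium | [Li]c1cccc(OCc2ccccc2)c1OCc1ccccc1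
F2 | step 2 | 2,3-bis(benzyloxy)benzoic acid | OC(=O)c1cccc(OCc2ccccc2)c1OCc1ccccc1
F3 | step 1 | 4-bromo-2,2-dimethyl-1,3-benzodioxole | CC1(C)Oc2cccc(Br)c2O1
F4 | step 1 | bromo(2,2-dimethyl-1,3-benzodioxole-4-carbonyl)(Xantphos)palladium(II) | O=C(c1cccc2OC(C)(C)Oc12)[Pd-2]1(Br)[P+](c2ccccc2)(c2ccccc2)c2cccc3c2Oc2c(cccc2[P+]1(c1ccccc1)c1ccccc1)C3(C)C
F5 | step 1 | octadecyl 2,2-dimethyl-1,3-benzodioxole-4-carboxylate | CCCCCCCCCCCCCCCCCCOC(=O)c1cccc2OC(C)(C)Oc12
F0 | step 3 | none | none
A1 | alternative 1 | 2,3-dihydroxybenzoic acid | OC(=O)c1cccc(O)c1O
A2 | alternative 1 | 1-bromooctadecane | CCCCCCCCCCCCCCCCCCBr
A3 | alternative 2 | 1,2-bis(methoxymethoxy)benzene | COCOc1ccccc1OCOC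
A4 | alternative 2 | 2,3-bis(methoxymethoxy)phenyllithium | [Li]c1cccc(OCOC)c1OCOC
A5 | alternative 2 | octadecyl chloroformate | CCCCCCCCCCCCCCCCCCOC(Cl)=O
A6 | alternative 2 | octadecyl 2,3-bis(methoxymethoxy)benzoate | CCCCCCCCCCCCCCCCCCOC(=O)c1cccc(OCOC)c1OCOC
A7 | alternative 3 | octadecyl 2-hydroxybenzoate | CCCCCCCCCCCCCCCCCCOC(=O)c1ccccc1O
A8 | alternative 3 | octadecyl 3-formyl-2-hydroxybenzoate | CCCCCCCCCCCCCCCCCCOC(=O)c1cccc(C=O)c1O
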